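**Retrosynthetic overview**
- The target is a benzylic ester. It is cut at the CH2–O(acyl) bond into the ring A acid 11 (haematommic acid, used as its potassium carboxylate) and the bis-MOM benzylic bromide 15 of ring B; the MOM groups come off last.
- The strategy rests on ring A, the formyl ring, numbered from the carbon bearing the ester carbonyl (position 1 carboxyl, 2 CH3, 3 H, 4 OH, 5 CHO, 6 OH). The carboxyl carbon and the methyl are neighbours, with oxygen on position 6 beside position 1 and only hydrogen on position 3 beside position 2. An aryne between positions 1 and 2, flanked by one methoxy group, forms both C–C bonds, taking methyl from MeMgBr at position 2 and CO2 at position 1.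
- The formyl carbon (on position 5 of ring A) and both ring A oxygens come from 4-bromo-2,6-difluorobenzaldehyde.
- Ring B comes from methyl atrarate: bis-MOM protection, then ester-directed lateral lithiation of the 6-methyl group and bromination.
- No ring is formed (both benzene rings are bought) and there are no stereocentres.

Key step: step 3

Remark on the chemistry: the very electron-rich aryl dimethyl acetal cannot survive the acidification that frees the carboxylic acid, so the key step is worked up with aqueous HCl and its product is carried on as the free aldehyde 10; the acetal acid 9 is an unisolated intermediate.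
Remark on the chemistry: radical bromination of a protected methyl atrarate would favour the more electron-rich 3-methyl group and the free ring position 5, so bromide 15 is made by lateral lithiation, which only the methyl ortho to the ester allows.

**Route**

Step 1
Reactants: 1 4-bromo-2,6-difluorobenzaldehyde
Product: 2 4-bromo-2,6-dimethoxybenzaldehyde
Conditions: NaOMe (2.5 equiv), MeOH, 65 °C
Reagents that add atoms: sodium methoxide, C[O-].[Na+]
Why: Nucleophilic aromatic substitution (SNAr), in which both fluorides are ortho to the formyl group and far better leaving groups than the para bromide, so methoxide should replace them and leave the bromine.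

Step 2
Reactants: 2 4-bromo-2,6-dimethoxybenzaldehyde
Product: 3 5-bromo-2-(dimethoxymethyl)-1,3-dimethoxybenzene
Conditions: HC(OMe)3, MeOH, p-TsOH·H2O (cat.), 50 °C; then Et3N
Reagents that add atoms: trimethyl orthoformate, COC(OC)OC; methanol, CO
Why: Acid-catalysed acetalisation driven by the orthoformate as water scavenger masks the aldehyde against the amide base and the Grignard reagent, and the basic quench should preserve the labile acetal.

Step 3
Reactants: 3 5-bromo-2-(dimethoxymethyl)-1,3-dimethoxybenzene; 4 methylmagnesium bromide; 5 carbon dioxide
Product: 10 3-formyl-2,4-dimethoxy-6-methylbenzoic acid, via ortho-bromoaryllithium 6 (not isolated), via 3-methoxyaryne 7 (not isolated), via arylmagnesium bromide 8 (not isolated), via acetal acid 9 (not isolated)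
Conditions: lithium 2,2,6,6-tetramethylpiperidide (1.3 equiv), THF, −78 °C; MeMgBr (3.5 equiv, Et2O), −78 °C to rt; CO2 (gas), −20 °C to rt; 2 M aq HCl, rt
Reagents that add atoms: methylmagnesium bromide, C[Mg]Br; carbon dioxide, O=C=O; water, O
Why: The hindered lithium amide removes one of the two equivalent ring protons of 3, each acidified by a flanking bromine and methoxy group, to give aryllithium 6, which the neighbouring methoxy oxygen should hold at −78 °C and which loses LiBr on warming to the only possible aryne 7 (triple bond between positions 1 and 2 of ring A). The closest known reaction type is the three-component coupling of a 3-alkoxyaryne, generated by ortho-metalation of a 3-haloanisole, with a Grignard reagent and CO2 (aryne carbomagnesiation then carboxylation). No ring is closed and no stereocentre is formed. The step needs methyl delivered to position 2 of ring A only: the inductively withdrawing methoxy group on position 6 makes the remote aryne carbon (position 2) the electrophilic one, and attack there leaves the magnesium on position 1 where the same oxygen stabilises and chelates it, while position 3 beside position 2 carries only hydrogen and exerts no opposing bias. It also needs the carbon nucleophile to outrun amine addition, which the bulk of tetramethylpiperidine and the excess of MeMgBr should secure, and a masked aldehyde, which the acetal provides until CO2 has trapped arylmagnesium 8 as the carboxylate of 9. Acidification then frees the acid and hydrolyses the acetal in the same work-up to give aldehyde acid 10.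

Step 4
Reactants: 10 3-formyl-2,4-dimethoxy-6-methylbenzoic acid
Product: 11 3-formyl-2,4-dihydroxy-6-methylbenzoic acid (haematommic acid)
Conditions: BBr3 (4 equiv), CH2Cl2, −78 °C to rt; then H2O, 0 °C
Reagents that add atoms: none
Why: Lewis-acid cleavage of aryl methyl ethers, in which boron binds each methoxy oxygen (helped by the neighbouring formyl and carboxyl carbonyls) and bromide removes the methyl group by SN2, the aldehyde and acid being released from their boron complexes on hydrolysis.

Step 5
Reactants: 12 methyl 2,4-dihydroxy-3,6-dimethylbenzoate (methyl atrarate)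
Product: 13 methyl 2,4-bis(methoxymethoxy)-3,6-dimethylbenzoate
Conditions: NaH (2.5 equiv), MOMCl (2.5 equiv), DMF, 0 °C to rt
Reagents that add atoms: chloromethyl methyl ether, COCCl
Why: Williamson-type O-alkylation of both sodium phenoxides (NaH is needed for the ester-chelated 2-OH) installs base-stable, acid-labile MOM acetals.

Step 6
Reactants: 13 methyl 2,4-bis(methoxymethoxy)-3,6-dimethylbenzoate
Product: 15 methyl 6-(bromomethyl)-2,4-bis(methoxymethoxy)-3-methylbenzoate, via benzylic lithium toluate anion 14 (not isolated)
Conditions: lithium diisopropylamide (1.15 equiv), THF, −78 °C; then cannulated into BrCCl2CCl2Br (1.5 equiv), THF, −78 °C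
Reagents that add atoms: 1,2-dibromo-1,1,2,2-tetrachloroethane, BrC(Cl)(Cl)C(Cl)(Cl)Br
Why: Lateral (benzylic) lithiation occurs only at the 6-methyl group, which is ortho to the ester and gives an ester-conjugated anion, whereas the 3-methyl group between two ethers is not acidified; the carbanion then attacks bromine of the polyhaloalkane (halophilic bromination with loss of tetrachloroethene), and inverse addition keeps the product away from unreacted anion.

Step 7
Reactants: 11 3-formyl-2,4-dihydroxy-6-methylbenzoic acid; 15 methyl 6-(bromomethyl)-2,4-bis(methoxymethoxy)-3-methylbenzoate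
Product: 17 [2-(methoxycarbonyl)-3,5-bis(methoxymethoxy)-4-methylphenyl]methyl 3-formyl-2,4-dihydroxy-6-methylbenzoate, via potassium haematommate 16 (not isolated)
Conditions: KHCO3 (1.0 equiv), DMF, rt; then 15 (0.95 equiv), rt
Reagents that add atoms: none
Why: SN2 O-alkylation of a carboxylate by a benzylic bromide, in which one equivalent of bicarbonate ionises only the carboxylic acid, both phenols stay hydrogen-bonded to the formyl and ester carbonyls, and the reaction at the benzylic carbon is indifferent to the crowding around the acyl carbon.

Step 8
Reactants: 17 [2-(methoxycarbonyl)-3,5-bis(methoxymethoxy)-4-methylphenyl]methyl 3-formyl-2,4-dihydroxy-6-methylbenzoate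
Product: 18 [3,5-dihydroxy-2-(methoxycarbonyl)-4-methylphenyl]methyl 3-formyl-2,4-dihydroxy-6-methylbenzoate (CNP0122264.0)
Conditions: HCl (1.25 M in MeOH), CH2Cl2, 0 °C to rt; aqueous work-up
Reagents that add atoms: none
Why: Acid-catalysed cleavage of the MOM acetals, with methanol trapping the methoxymethyl cation as dimethoxymethane so that the phenol rings are not alkylated, while the di-ortho-substituted benzylic ester and the methyl ester are too hindered to transesterify and the benzylic C–O bond, meta to both hydroxyls and ortho to the ester, should not ionise.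

**Compound list**
1 | 4-bromo-2,6-difluorobenzaldehyde | O=Cc1c(F)cc(Br)cc1F | starting material
2 | 4-bromo-2,6-dimethoxybenzaldehyde | COc1cc(Br)cc(OC)c1C=O | intermediate
3 | 5-bromo-2-(dimethoxymethyl)-1,3-dimethoxybenzene | COC(OC)c1c(OC)cc(Br)cc1OC | intermediate
4 | methylmagnesium bromide | C[Mg]Br | starting material
5 | carbon dioxide | O=C=O | starting material
6 | [6-bromo-3-(dimethoxymethyl)-2,4-dimethoxyphenyl]lithium | [Li]c1c(Br)cc(OC)c(C(OC)OC)c1OC | intermediate
7 | 4-(dimethoxymethyl)-3,5-dimethoxy-1,2-didehydrobenzene (aryne between positions 1 and 2 of ring A) | COC(OC)C1=C(OC)C#CC=C1OC | intermediate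
8 | [3-(dimethoxymethyl)-2,4-dimethoxy-6-methylphenyl]magnesium bromide | COC(OC)c1c(OC)cc(C)c([Mg]Br)c1OC | intermediate
9 | 3-(dimethoxymethyl)-2,4-dimethoxy-6-methylbenzoic acid (formed as its carboxylate salt) | COC(OC)c1c(OC)cc(C)c(C(=O)O)c1OC | intermediate
10 | 3-formyl-2,4-dimethoxy-6-methylbenzoic acid | COc1cc(C)c(C(=O)O)c(OC)c1C=O | intermediate
11 | 3-formyl-2,4-dihydroxy-6-methylbenzoic acid | Cc1cc(O)c(C=O)c(O)c1C(=O)O | intermediate
12 | methyl 2,4-dihydroxy-3,6-dimethylbenzoate | COC(=O)c1c(C)cc(O)c(C)c1O | starting material
13 | methyl 2,4-bis(methoxymethoxy)-3,6-dimethylbenzoate | COCOc1cc(C)c(C(=O)OC)c(OCOC)c1C | intermediate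
14 | {[2-(methoxycarbonyl)-3,5-bis(methoxymethoxy)-4-methylphenyl]methyl}lithium | [Li]Cc1cc(OCOC)c(C)c(OCOC)c1C(=O)OC | intermediate
15 | methyl 6-(bromomethyl)-2,4-bis(methoxymethoxy)-3-methylbenzoate | COCOc1cc(CBr)c(C(=O)OC)c(OCOC)c1C | intermediate
16 | potassium 3-formyl-2,4-dihydroxy-6-methylbenzoate | Cc1cc(O)c(C=O)c(O)c1C(=O)[O-].[K+] | intermediate
17 | [2-(methoxycarbonyl)-3,5-bis(methoxymethoxy)-4-methylphenyl]methyl 3-formyl-2,4-dihydroxy-6-methylbenzoate | COC(=O)c1c(COC(=O)c2c(C)cc(O)c(C=O)c2O)cc(OCOC)c(C)c1OCOC | intermediate
18 | [3,5-dihydroxy-2-(methoxycarbonyl)-4-methylphenyl]methyl 3-formyl-2,4-dihydroxy-6-methylbenzoate | COC(=O)c1c(COC(=O)c2c(C)cc(O)c(C=O)c2O)cc(O)c(C)c1O | target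

**Step count and risks**
Total steps: 8. Longest linear sequence: 6 (steps 1, 2, 3, 4, 7, 8); ring B is made in steps 5 and 6.

Steps most likely to fail:

1. Step 3. The aryne may be consumed by aryllithium 6 or by the amide before methyl transfer, or bromine may migrate between ring positions before LiBr is lost, so that carbomagnesiation becomes inefficient. The fallback builds the two bonds one at a time by cross-coupling and halogen–lithium exchange. It sets out from 2: Suzuki–Miyaura methylation (trimethylboroxine, [1,1'-bis(diphenylphosphino)ferrocene]palladium dichloride PdCl2(dppf), K2CO3, dioxane/H2O, 90 °C) would give 2,6-dimethoxy-4-methylbenzaldehyde F1. N-Bromosuccinimide in MeCN would brominate one of the two equivalent activated ring positions (each ortho to one methoxy group and para to the other) to give 3-bromo-2,6-dimethoxy-4-methylbenzaldehyde F2. Acetalisation as in step 2 would give 2-bromo-4-(dimethoxymethyl)-3,5-dimethoxy-1-methylbenzene F3. n-BuLi in THF at −78 °C would give [3-(dimethoxymethyl)-2,4-dimethoxy-6-methylphenyl]lithium F4, and CO2 followed by aqueous HCl would bring the sequence back to the route at 9 and, after the same hydrolysis, at 10.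

2. Step 6. The benzylic bromide may be deprotonated or alkylated by unreacted anion 14 (over-bromination, bibenzyl coupling). The fallback uses an oxygen electrophile and lactone opening in place of a halogen electrophile. It sets out from 13: the lithium amide followed by 2-(phenylsulfonyl)-3-phenyloxaziridine would hydroxylate the benzylic anion, and the alkoxide would close onto the ester to give 5,7-bis(methoxymethoxy)-6-methyl-3H-2-benzofuran-1-one F5. KOH in aqueous MeOH would open the lactone to potassium 6-(hydroxymethyl)-2,4-bis(methoxymethoxy)-3-methylbenzoate F6. After evaporation, MeI in DMF at rt would give methyl 6-(hydroxymethyl)-2,4-bis(methoxymethoxy)-3-methylbenzoate F7. Appel bromination (CBr4, PPh3, CH2Cl2, 0 °C), carried out at once before the alcohol relactonises, would come back to the route at 15.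

3. Step 7. Alkylation of the acidic phenoxide on position 4 of ring A may compete with the carboxylate (loss of chemoselectivity), or 11 may decarboxylate under base. The fallback forms the ester before any phenol of ring A is unmasked. It sets out from 10: KHCO3 in DMF would give potassium 3-formyl-2,4-dimethoxy-6-methylbenzoate F8, and alkylation with 15 would give [2-(methoxycarbonyl)-3,5-bis(methoxymethoxy)-4-methylphenyl]methyl 3-formyl-2,4-dimethoxy-6-methylbenzoate F9. BCl3 in CH2Cl2 (−78 to 0 °C) would then cleave both MOM ethers and, by chelation to the formyl and ester carbonyls, both methyl ethers, coming back to the route at 18.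

**Further compounds**
F1 | step 3 | 2,6-dimethoxy-4-methylbenzaldehyde | COc1cc(C)cc(OC)c1C=O
F2 | step 3 | 3-bromo-2,6-dimethoxy-4-methylbenzaldehyde | COc1cc(C)c(Br)c(OC)c1C=O
F3 | step 3 | 2-bromo-4-(dimethoxymethyl)-3,5-dimethoxy-1-methylbenzene | COC(OC)c1c(OC)cc(C)c(Br)c1OC
F4 | step 3 | [3-(dimethoxymethyl)-2,4-dimethoxy-6-methylphenyl]lithium | COC(OC)c1c(OC)cc(C)c([Li])c1OC
F5 | step 6 | 5,7-bis(methoxymethoxy)-6-methyl-3H-2-benzofuran-1-one | O=C1OCc2cc(OCOC)c(C)c(OCOC)c21
F6 | step 6 | potassium 6-(hydroxymethyl)-2,4-bis(methoxymethoxy)-3-methylbenzoate | COCOc1cc(CO)c(C(=O)[O-])c(OCOC)c1C.[K+]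
F7 | step 6 | methyl 6-(hydroxymethyl)-2,4-bis(methoxymethoxy)-3-methylbenzoate | COCOc1cc(CO)c(C(=O)OC)c(OCOC)c1C
F8 | step 7 | potassium 3-formyl-2,4-dimethoxy-6-methylbenzoate | COc1cc(C)c(C(=O)[O-])c(OC)c1C=O.[K+]
F9 | step 7 | [2-(methoxycarbonyl)-3,5-bis(methoxymethoxy)-4-methylphenyl]methyl 3-formyl-2,4-dimethoxy-6-methylbenzoate | COC(=O)c1c(COC(=O)c2c(C)cc(OC)c(C=O)c2OC)cc(OCOC)c(C)c1OCOC
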